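## Analysis of the target

Acerosin is an achiral flavone: a benzopyran-4-one (rings A and C) carrying a 3-hydroxy-4-methoxyphenyl ring B at C2. There are no stereocenters, so every selectivity question is one of regiochemistry. Ring A is fully substituted, with O1 at C8a, OMe at C8, OH at C7, OMe at C6, OH at C5 and the carbonyl carbon at C4a. Free and methylated oxygens alternate around it, so the pattern has to be built in and cannot be adjusted late by selective methylation or demethylation. The sensitive groups are the three phenols (a chelated 5-OH, an acidic 7-OH, and the 3'-OH), the electron-rich ring A, which oxidizes easily as its phenoxide, the pyranone ring, which hard nucleophiles open at C2, and the aryl methyl ethers, which rule out strong Lewis acids. The difficulty is to tell five oxygens on ring A apart and to place OH at C3' and OMe at C4' in ring B, not the reverse. Ring A is simplified by a hidden symmetry: the 2,6-dihydroxyacetophenone behind it is mirror-symmetric, so closure of ring C through either phenol gives the same chromone. The strategy rests on ring B. C3'–OH sits beside C4'–OMe, and the only carbon substituent (C1') is para to the methoxy group. This is the pattern left when 3-methoxyfuran adds to a terminal alkyne and the oxygen bridge is opened: the furan oxygen becomes the C3' hydroxyl, furan C3 becomes C4', and the two alkyne carbons become C1' and C2'.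

## Retrosynthetic reasoning

The target 14 is traced back to its 7-benzyl ether 13 by cutting the O7–benzyl bond. O7 is the phenol oxygen of the starting material 1. It must be masked during the ring brominations and told apart from the two oxygens introduced later (O1 and O5). One benzyl group does both jobs and is removed at the end by neutral hydrogenolysis, which the flavone C2=C3 bond and the methyl ethers should survive.

Ring B of 13 is disconnected at C2'–C3' and C1'–C6', with the C3' hydroxyl oxygen reconnected to C6' as a bridge. This gives 2-ethynylchromone 10 and 3-methoxyfuran 11. These bonds are chosen over the classical cut through ring C because they remove ring B as a single small diene that already holds both ring B oxygens in the correct relationship. The 3'-hydroxyl then appears free, with no protecting group. The forward reaction has to control two orientations: the cycloaddition must join the furan carbon next to the methoxy group to the terminal alkyne carbon, and the bridge must open at C6' and not at C3'.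

The terminal alkyne of 10 is traced to silyl alkyne 9 (C–Si bond). The silyl group is needed earlier, where an acidic alkyne C–H and an unhindered alkyne terminus would not survive enolate chemistry.

Ring C of 9 is opened at O1–C2 to give diketone 8. Because 8 has two equivalent phenols flanking the acyl group, the forward cyclodehydration has no regiochemical choice, and the phenol not used becomes the 5-OH.

Diketone 8 is cut at the C2–C3 bond (chromone numbering) into acetophenone 6 and the alkynoate ester 7. This is a Claisen-type acylation that brings in C2 and both alkyne carbons in one step.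

Acetophenone 6 is cut at the aryl–acyl bond to give resorcinol 4. This has a single ring C–H, flanked by both hydroxyls, so the acylation can occur at one position only.

The two hydroxyls of 4 (the future O1 and O5) are traced through C–Br bonds to dibromide 3, then to benzyl ether 2 and 2,6-dimethoxyphenol 1. In 2 the central benzyloxy group is twisted out of conjugation by its two neighbours, so the outer methoxy groups should direct both brominations to the two positions that must carry oxygen.

## Alternatives that were turned down

Alternative 1: Here C3 of ring C is excised, contracting the pyranone to the 3-silyloxybenzofuran A2. In the forward direction dichlorocarbene would add to the enol ether double bond of A2, and the dichlorocyclopropane would open with loss of chloride and the silyl group to give the 3-chloroflavone A1. One hydrogenolysis would then remove three benzyl groups and the chlorine to give 14. In its favour, ring B arrives as a ready-made aryl unit with its oxygens already placed, so ring B poses no regiochemical question. On that point it is stronger than the chosen route. Carbene ring expansion of cyclic silyl enol ethers and electron-rich heteroarenes is also an established reaction type. Against it, the alkene of A2 that must accept the carbene is tetrasubstituted and crowded by the aryl group and a peri benzyloxy group. Two very electron-rich arenes compete for the electrophilic carbene. The 2-arylbenzofuranone behind A2 autoxidizes readily at C2. The chlorine is installed only to be removed. The route still needs the same pentaoxygenated ring A arene, three benzyl groups instead of one, and is no shorter. The chosen route carries a regiochemical risk in its cycloaddition but has no halogen detour and a single protecting group.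

Alternative 2: The O1–C8a bond is cut, leading back to the diaryl 1,3-diketone A4. Anodic oxidation of its enol would make the enol oxygen attack an ortho C–H of the syringyl ring to give flavone A3. In its favour, this is the shortest way to the flavone skeleton. A4 should come from one Claisen condensation of two simple aryl carbonyl partners. The syringyl ring is symmetric, and the carbon attacked is ortho and para to methoxy groups. In step count to the skeleton it is clearly stronger than the chosen route. Against it, A3 still has hydrogen at C5. Reaching 14 would need a second, late C–H hydroxylation at the most hindered position of the molecule, between the C6 methoxy group and the C4 carbonyl. The anodic step itself must discriminate between the enol, the guaiacyl-type ring B and two benzyl ethers of similar oxidation potential, and over-oxidation of the product is likely. The chosen route is longer but carries all five ring A oxygens from the start, and its one uncertain step changes no oxidation level.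

Alternative 3: Ring A is disconnected at C5–C6, leading to the 4-pyranone ester A6 with a 1,3-dimethoxy-2-oxopropyl side chain. Double deprotonation would let the terminal carbon of the chain attack the neighbouring ester in a Dieckmann-type closure. Enolization would then give 3'-O-benzylacerosin A5, one debenzylation from 14. In its favour, the ring A oxygen pattern is written into an open chain, so no arene has to be functionalized selectively. The 5- and 7-hydroxyls emerge free, and no transition-metal coupling is needed. On these points it matches or exceeds the chosen route. Against it, A6 is a tetrasubstituted pyranone with a fragile α,α'-dialkoxy ketone, and it would take more steps to make than the four aromatic steps that give ring A here. The key step also needs a second deprotonation at the less acidic terminal carbon after the doubly activated methine, in a substrate where an amide base can attack the pyranone or the ester and the α-alkoxy ketone can eliminate. The chosen route puts comparable risk into one cycloaddition on a robust substrate and reaches it by shorter, conventional chemistry.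

Key step: step 8

Remark: 3-methoxyfuran 11 and ester 7 are taken as purchased reagents; diketone 8 is written as its diketo tautomer although it should exist largely as an enol or cyclic hemiketal, and cycloadduct 12 is racemic (one enantiomer is written).

## Route

Step 1
Reactants: 1 2,6-dimethoxyphenol
Product: 2 2-(benzyloxy)-1,3-dimethoxybenzene
Conditions: BnBr (1.1 equiv), K2CO3 (1.5 equiv), DMF, 60 °C
Reagents that add atoms: benzyl bromide, BrCc1ccccc1
Why: Williamson ether synthesis; the phenoxide is the only nucleophile and benzyl bromide is a reactive SN2 electrophile.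

Step 2
Reactants: 2 2-(benzyloxy)-1,3-dimethoxybenzene
Product: 3 3-(benzyloxy)-1,5-dibromo-2,4-dimethoxybenzene
Conditions: NBS (2.1 equiv), MeCN, 0 °C → rt, dark
Reagents that add atoms: N-bromosuccinimide, O=C1CCC(=O)N1Br
Why: Electrophilic aromatic bromination; the flanked central benzyloxy group is twisted out of conjugation, so the two outer methoxy groups direct both brominations to the positions ortho to one OMe and para to the other, not to the position para to OBn. A polar solvent and darkness should suppress benzylic radical bromination.

Step 3
Reactants: 3 3-(benzyloxy)-1,5-dibromo-2,4-dimethoxybenzene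
Product: 4 5-(benzyloxy)-4,6-dimethoxybenzene-1,3-diol
Conditions: Pd2(dba)3 (2 mol %), tBuXPhos (8 mol %), KOH (6 equiv), 1,4-dioxane/H2O (1:1), degassed, 100 °C; then 1 M HCl
Reagents that add atoms: potassium hydroxide, [K+].[OH-]
Why: Palladium-catalysed hydroxylation of aryl bromides with hydroxide (a Buchwald–Hartwig-type C–O coupling); zerovalent palladium inserts into each C–Br bond and the bulky biarylphosphine enforces C–O reductive elimination. Benzyl and methyl ethers are inert to hot aqueous KOH, and exclusion of air protects the electron-rich resorcinol dianion.

Step 4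
Reactants: 4 5-(benzyloxy)-4,6-dimethoxybenzene-1,3-diol
Product: 6 1-[4-(benzyloxy)-2,6-dihydroxy-3,5-dimethoxyphenyl]ethan-1-one, via ketiminium chloride 5 (not isolated)
Conditions: MeCN (3 equiv), ZnCl2 (1 equiv), HCl (g), Et2O, 0 °C; then H2O, 90 °C
Reagents that add atoms: acetonitrile, CC#N; water, O
Why: Hoesch acylation; the HCl/ZnCl2-activated nitrile attacks the only ring C–H, which is ortho to both hydroxyls and para to the benzyloxy group, and hot water hydrolyses ketiminium salt 5 to the ketone. Anhydrous HCl in ether at 0 °C and a short aqueous heating should spare the benzyl ether.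

Step 5
Reactants: 6 1-[4-(benzyloxy)-2,6-dihydroxy-3,5-dimethoxyphenyl]ethan-1-one; 7 ethyl 3-(trimethylsilyl)prop-2-ynoate
Product: 8 1-[4-(benzyloxy)-2,6-dihydroxy-3,5-dimethoxyphenyl]-5-(trimethylsilyl)pent-4-yne-1,3-dione
Conditions: LiN(SiMe3)2 (4.2 equiv), THF, −78 °C; then 7 (1.2 equiv), −78 → −30 °C; 1 M HCl quench at −30 °C
Reagents that add atoms: none
Why: Claisen-type C-acylation of a hydroxyacetophenone polyanion; the dilithium phenoxide lithium enolate attacks the ester carbonyl, which the sp-hybridized substituent activates, and the fourth equivalent of base takes up the acidic diketone so that it is not attacked again. The silyl group removes the acidic alkyne C–H and blocks conjugate addition at the alkyne terminus.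

Step 6
Reactants: 8 1-[4-(benzyloxy)-2,6-dihydroxy-3,5-dimethoxyphenyl]-5-(trimethylsilyl)pent-4-yne-1,3-dione
Product: 9 7-(benzyloxy)-5-hydroxy-6,8-dimethoxy-2-[(trimethylsilyl)ethynyl]-4H-chromen-4-one
Conditions: TsOH·H2O (0.1 equiv), 4 Å MS, PhMe, 50 °C
Reagents that add atoms: none
Why: Acid-catalysed cyclodehydration of a 1-(2-hydroxyaryl)-1,3-diketone, as in the closing step of a Baker–Venkataraman chromone synthesis; either of the two equivalent phenols adds 6-exo-trig to the alkynyl ketone carbonyl and the hemiketal loses water, leaving the other phenol as the chelated 5-OH. The bulky silyl group shields the alkyne terminus from the competing 6-endo-dig attack of the enol oxygen, and dry conditions avoid alkyne hydration.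

Step 7
Reactants: 9 7-(benzyloxy)-5-hydroxy-6,8-dimethoxy-2-[(trimethylsilyl)ethynyl]-4H-chromen-4-one
Product: 10 7-(benzyloxy)-2-ethynyl-5-hydroxy-6,8-dimethoxy-4H-chromen-4-one
Conditions: Bu4NF (1.1 equiv), AcOH (1.5 equiv), THF, −20 → 0 °C
Reagents that add atoms: none
Why: Fluoride-induced protodesilylation of an alkynylsilane; buffering with acetic acid keeps the medium non-basic, so the pyranone and the electrophilic terminal alkyne do not meet alkoxide, as they would in basic methanol.

Step 8
Reactants: 10 7-(benzyloxy)-2-ethynyl-5-hydroxy-6,8-dimethoxy-4H-chromen-4-one; 11 3-methoxyfuran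
Product: 13 7-O-benzylacerosin (7-(benzyloxy)-5-hydroxy-2-(3-hydroxy-4-methoxyphenyl)-6,8-dimethoxy-4H-chromen-4-one), via oxanorbornadiene cycloadduct 12 (not isolated)
Conditions: 11 (5 equiv), PhMe, 80 °C, sealed tube; evaporate; then camphorsulfonic acid (0.2 equiv), CH2Cl2, 0 °C → rt
Reagents that add atoms: none
Why: Furan 11 is an electron-rich diene whose most nucleophilic terminus is C2, the enol ether β-carbon next to the methoxy group, while the terminal alkyne carbon of 10 is the electrophilic δ-terminus of the enynone C≡C–C2=C3–C4=O, further polarized by the chelated 5-OH···O=C4 hydrogen bond. A normal-demand, asynchronous [4+2] cycloaddition should therefore join furan C2 to the terminal alkyne carbon (C3'–C2') and furan C5 to the internal one (C6'–C1'), the "para" orientation expected for a 2-donor diene and a monosubstituted dienophile. Ring B closes as the six-membered carbocycle of 7-oxanorbornadiene 12 in this one intermolecular cycloaddition; its two bridgehead stereocenters are cis by the bicyclic constraint, form as a racemate and vanish on aromatization, so no stereocontrol is needed. The closest known reaction type is the Diels–Alder reaction of furans with electron-poor alkynes, followed by acid-promoted isomerization of the 7-oxanorbornadiene to a phenol. Anhydrous acid protonates the bridging oxygen and the O–C6' bond ionizes, because only that cation is a vinylogous oxocarbenium ion (C6'–C5'=C4'–OMe); ionization at C3' would put the methoxy group on the central carbon of an allyl cation or place charge next to the electron-poor chromone. Loss of the C3' proton then aromatizes the ring and leaves OH on C3' beside OMe on C4'. The alkyne should react in preference to the chromone C2=C3 bond, which is trisubstituted and part of a vinylogous ester, and the excess of 11 together with the irreversible aromatization offsets the retro-Diels–Alder equilibrium typical of furans. The benzyl ether, the chelated phenol and the methyl ethers are inert to heat and to catalytic sulfonic acid.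

Step 9
Reactants: 13 7-O-benzylacerosin
Product: 14 acerosin (5,7-dihydroxy-2-(3-hydroxy-4-methoxyphenyl)-6,8-dimethoxy-4H-chromen-4-one)
Conditions: H2 (1 atm), 10% Pd/C, EtOAc/MeOH (1:1), rt
Reagents that add atoms: none
Why: Catalytic hydrogenolysis of the benzylic C–O bond; at 1 atm and room temperature the conjugated C2=C3 bond of a flavone and the aryl methyl ethers should not be reduced.

## Compound list

1 | 2,6-dimethoxyphenol | COc1cccc(OC)c1O | starting material
2 | 2-(benzyloxy)-1,3-dimethoxybenzene | COc1cccc(OC)c1OCc1ccccc1 | intermediate
3 | 3-(benzyloxy)-1,5-dibromo-2,4-dimethoxybenzene | COc1c(Br)cc(Br)c(OC)c1OCc1ccccc1 | intermediate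
4 | 5-(benzyloxy)-4,6-dimethoxybenzene-1,3-diol | COc1c(O)cc(O)c(OC)c1OCc1ccccc1 | intermediate
5 | 1-[4-(benzyloxy)-2,6-dihydroxy-3,5-dimethoxyphenyl]ethan-1-iminium chloride (ketiminium chloride, not isolated) | CC(=[NH2+])c1c(O)c(OC)c(OCc2ccccc2)c(OC)c1O.[Cl-] | intermediate
6 | 1-[4-(benzyloxy)-2,6-dihydroxy-3,5-dimethoxyphenyl]ethan-1-one | CC(=O)c1c(O)c(OC)c(OCc2ccccc2)c(OC)c1O | intermediate
7 | ethyl 3-(trimethylsilyl)prop-2-ynoate (ethyl 3-(trimethylsilyl)propiolate) | CCOC(=O)C#C[Si](C)(C)C | starting material
8 | 1-[4-(benzyloxy)-2,6-dihydroxy-3,5-dimethoxyphenyl]-5-(trimethylsilyl)pent-4-yne-1,3-dione | C[Si](C)(C)C#CC(=O)CC(=O)c1c(O)c(OC)c(OCc2ccccc2)c(OC)c1O | intermediate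
9 | 7-(benzyloxy)-5-hydroxy-6,8-dimethoxy-2-[(trimethylsilyl)ethynyl]-4H-chromen-4-one | C[Si](C)(C)C#Cc1cc(=O)c2c(O)c(OC)c(OCc3ccccc3)c(OC)c2o1 | intermediate
10 | 7-(benzyloxy)-2-ethynyl-5-hydroxy-6,8-dimethoxy-4H-chromen-4-one | C#Cc1cc(=O)c2c(O)c(OC)c(OCc3ccccc3)c(OC)c2o1 | intermediate
11 | 3-methoxyfuran | COc1ccoc1 | starting material
12 | 7-(benzyloxy)-5-hydroxy-6,8-dimethoxy-2-(5-methoxy-7-oxabicyclo[2.2.1]hepta-2,5-dien-2-yl)-4H-chromen-4-one (racemic, one enantiomer written; not isolated) | COC1=C[C@H]2O[C@@H]1C=C2c1cc(=O)c2c(O)c(OC)c(OCc3ccccc3)c(OC)c2o1 | intermediate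
13 | 7-O-benzylacerosin, 7-(benzyloxy)-5-hydroxy-2-(3-hydroxy-4-methoxyphenyl)-6,8-dimethoxy-4H-chromen-4-one | COc1ccc(-c2cc(=O)c3c(O)c(OC)c(OCc4ccccc4)c(OC)c3o2)cc1O | intermediate
14 | acerosin, 5,7-dihydroxy-2-(3-hydroxy-4-methoxyphenyl)-6,8-dimethoxy-4H-chromen-4-one | COc1ccc(-c2cc(=O)c3c(O)c(OC)c(O)c(OC)c3o2)cc1O | target

## Step count and risk

Total step count: 9. Longest linear sequence: 9 steps (1 → 14); compounds 7 and 11 are purchased.

Step 8 (key step). The most likely failure is a slow cycloaddition, because the alkyne is activated only through the chromone as a vinylogous ynone. The furan could then decompose or the adduct revert before the bridge is opened. A stepwise Michael-type path is also possible, in which furan C2 attacks the alkyne terminus and then loses a proton, giving C-alkenylation of the furan with no ring closure. Wet acid could hydrolyse the enol ether of the adduct in place of opening the bridge. The fallback gives up building ring B and brings it in preformed. It sets out from 6. Commercial 3-(benzyloxy)-4-methoxybenzoic acid is converted with oxalyl chloride into 3-(benzyloxy)-4-methoxybenzoyl chloride F1. The polyanion of 6 (LiN(SiMe3)2, THF, −78 °C) is C-aroylated with it to give 1-[4-(benzyloxy)-2,6-dihydroxy-3,5-dimethoxyphenyl]-3-[3-(benzyloxy)-4-methoxyphenyl]propane-1,3-dione F2. Cyclodehydration with catalytic H2SO4 in AcOH at 60 °C should give 7,3'-di-O-benzylacerosin F3. Hydrogenolysis of both benzyl ethers over 10% Pd/C rejoins the route at 14.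

Step 5 (with step 6). Acylation of the trianion may be incomplete or unselective, through poor solubility, conjugate addition to the alkynoate, or early loss of silicon to the ethoxide released. In step 6 the enol oxygen may attack the alkyne in a 6-endo-dig closure to a γ-pyrone, or the alkyne may be hydrated. The fallback builds the chromone first and the alkyne afterwards. It sets out from 6. Claisen condensation with diethyl oxalate (NaOEt, EtOH) and ring closure with HCl in EtOH in the same operation should give ethyl 7-(benzyloxy)-5-hydroxy-6,8-dimethoxy-4-oxo-4H-chromene-2-carboxylate F4. NaBH4 in MeOH/THF at 0 °C reduces the activated ester to 7-(benzyloxy)-5-hydroxy-2-(hydroxymethyl)-6,8-dimethoxy-4H-chromen-4-one F5. MnO2 in CH2Cl2 oxidizes this allylic-type alcohol to 7-(benzyloxy)-5-hydroxy-6,8-dimethoxy-4-oxo-4H-chromene-2-carbaldehyde F6. Seyferth–Gilbert homologation with the Ohira–Bestmann reagent (K2CO3, MeOH, 0 °C) rejoins the route at 10.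

Step 3. The second hydroxylation may stall, because the intermediate bromophenoxide is very electron-rich and slow in oxidative addition. Phenoxide may also couple with remaining aryl bromide to give diaryl ethers, and the product dianion may be oxidized by traces of air. The fallback forms C–B bonds first. It sets out from 3. Double Miyaura borylation (B2pin2, Pd(dppf)Cl2, KOAc, 1,4-dioxane, 90 °C) should give 2,2'-[5-(benzyloxy)-4,6-dimethoxy-1,3-phenylene]bis(4,4,5,5-tetramethyl-1,3,2-dioxaborolane) F7. Oxidation with H2O2/NaOH in THF at 0 °C rejoins the route at 4.

Step 4. Attack through oxygen may give an imidate ester in place of C-acylation, reaction at the position flanked by two hydroxyls may be sluggish, and HCl/ZnCl2 may partly remove the benzyl group. The fallback switches from electrophilic to anionic acylation. It sets out from 4. Both phenols are protected (MOMCl, iPr2NEt, CH2Cl2) to give 3-(benzyloxy)-2,4-dimethoxy-1,5-bis(methoxymethoxy)benzene F8. Directed ortho-lithiation between the two MOM ethers (n-BuLi, THF, 0 °C) and quenching with N-methoxy-N-methylacetamide should give 1-[4-(benzyloxy)-3,5-dimethoxy-2,6-bis(methoxymethoxy)phenyl]ethan-1-one F9. Methanolic HCl at 40 °C removes both MOM groups and rejoins the route at 6.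

## Further compounds

F1 | step 8 | 3-(benzyloxy)-4-methoxybenzoyl chloride | COc1ccc(C(Cl)=O)cc1OCc1ccccc1
F2 | step 8 | 1-[4-(benzyloxy)-2,6-dihydroxy-3,5-dimethoxyphenyl]-3-[3-(benzyloxy)-4-methoxyphenyl]propane-1,3-dione | COc1ccc(C(=O)CC(=O)c2c(O)c(OC)c(OCc3ccccc3)c(OC)c2O)cc1OCc1ccccc1
F3 | step 8 | 7,3'-di-O-benzylacerosin, 7-(benzyloxy)-2-[3-(benzyloxy)-4-methoxyphenyl]-5-hydroxy-6,8-dimethoxy-4H-chromen-4-one | COc1ccc(-c2cc(=O)c3c(O)c(OC)c(OCc4ccccc4)c(OC)c3o2)cc1OCc1ccccc1
F4 | step 5 | ethyl 7-(benzyloxy)-5-hydroxy-6,8-dimethoxy-4-oxo-4H-chromene-2-carboxylate | CCOC(=O)c1cc(=O)c2c(O)c(OC)c(OCc3ccccc3)c(OC)c2o1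
F5 | step 5 | 7-(benzyloxy)-5-hydroxy-2-(hydroxymethyl)-6,8-dimethoxy-4H-chromen-4-one | OCc1cc(=O)c2c(O)c(OC)c(OCc3ccccc3)c(OC)c2o1
F6 | step 5 | 7-(benzyloxy)-5-hydroxy-6,8-dimethoxy-4-oxo-4H-chromene-2-carbaldehyde | O=Cc1cc(=O)c2c(O)c(OC)c(OCc3ccccc3)c(OC)c2o1
F7 | step 3 | 2,2'-[5-(benzyloxy)-4,6-dimethoxy-1,3-phenylene]bis(4,4,5,5-tetramethyl-1,3,2-dioxaborolane) | COc1c(B2OC(C)(C)C(C)(C)O2)cc(B2OC(C)(C)C(C)(C)O2)c(OC)c1OCc1ccccc1
F8 | step 4 | 3-(benzyloxy)-2,4-dimethoxy-1,5-bis(methoxymethoxy)benzene | COCOc1cc(OCOC)c(OC)c(OCc2ccccc2)c1OC
F9 | step 4 | 1-[4-(benzyloxy)-3,5-dimethoxy-2,6-bis(methoxymethoxy)phenyl]ethan-1-one | CC(=O)c1c(OCOC)c(OC)c(OCc2ccccc2)c(OC)c1OCOC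
A1 | alternative 1 | 5,7-bis(benzyloxy)-2-[3-(benzyloxy)-4-methoxyphenyl]-3-chloro-6,8-dimethoxy-4H-chromen-4-one | COc1ccc(-c2oc3c(OC)c(OCc4ccccc4)c(OC)c(OCc4ccccc4)c3c(=O)c2Cl)cc1OCc1ccccc1
A2 | alternative 1 | {[4,6-bis(benzyloxy)-2-[3-(benzyloxy)-4-methoxyphenyl]-5,7-dimethoxy-1-benzofuran-3-yl]oxy}(tert-butyl)dimethylsilane | COc1ccc(-c2oc3c(OC)c(OCc4ccccc4)c(OC)c(OCc4ccccc4)c3c2O[Si](C)(C)C(C)(C)C)cc1OCc1ccccc1
A3 | alternative 2 | 7-(benzyloxy)-2-[3-(benzyloxy)-4-methoxyphenyl]-6,8-dimethoxy-4H-chromen-4-one | COc1ccc(-c2cc(=O)c3cc(OC)c(OCc4ccccc4)c(OC)c3o2)cc1OCc1ccccc1
A4 | alternative 2 | 1-[4-(benzyloxy)-3,5-dimethoxyphenyl]-3-[3-(benzyloxy)-4-methoxyphenyl]propane-1,3-dione | COc1ccc(C(=O)CC(=O)c2cc(OC)c(OCc3ccccc3)c(OC)c2)cc1OCc1ccccc1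
A5 | alternative 3 | 3'-O-benzylacerosin, 2-[3-(benzyloxy)-4-methoxyphenyl]-5,7-dihydroxy-6,8-dimethoxy-4H-chromen-4-one | COc1ccc(-c2cc(=O)c3c(O)c(OC)c(O)c(OC)c3o2)cc1OCc1ccccc1
A6 | alternative 3 | methyl 6-[3-(benzyloxy)-4-methoxyphenyl]-2-(1,3-dimethoxy-2-oxopropyl)-4-oxo-4H-pyran-3-carboxylate | COCC(=O)C(OC)c1oc(-c2ccc(OC)c(OCc3ccccc3)c2)cc(=O)c1C(=O)OC
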